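## Retrosynthetic overview

1. The cyclopentane of the cis-hydroazulene is cut across C2–C3 and C1–C8a (azulene locants): a formal [3+2] union of a seven-membered-ring fragment (C3–C3a–C8a) with a 1,1-disubstituted alkene that already carries the complete δ-lactone.
2. Enabling feature: the exocyclic C8=CH2 of the seven-membered ring sits on the carbon next to ring-fusion carbon C8a, so C8(=CH2)/C8a/C3a/C3 is a latent vinylcyclopropane (cyclopropane C8a–C3a–C3). A thiyl radical adds to the methylidene, the cyclopropane opens at C8a–C3, and the thiyl radical leaves again to restore C8=CH2.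
3. The C1 methyl passes through the key step at the aldehyde oxidation level (a 2-lactonyl acrolein, from allylic oxidation of the isopropenyl lactone), which makes the alkene a radical acceptor; it is reduced back to CH3 in the last step.
4. Ring order: seven-membered ring (Ito–Saegusa expansion), then cyclopropane (CBS reduction, directed Simmons–Smith; fixes C3a); δ-lactone (malate-dianion Claisen fixes lactone C4/C5, Mitsunobu inversion fixes C3); cyclopentane last (key step; fixes C8a and C1).

Key step: step 17

Remark: compounds 3 and 4 are racemic and are written without stereodescriptors; their stereocentres are erased in step 3. Hydroazulene locants follow azulene (C1 quaternary, C3a/C8a ring fusion, C8 methylidene); the lactone is numbered as oxan-2-one.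

## Route

Step 1
Reactants: 1 3-methylcyclohex-2-en-1-one
Product: 2 trimethyl[(3,3-dimethylcyclohex-1-en-1-yl)oxy]silane
Conditions: MeMgBr, CuBr·SMe2 (5 mol %), TMSCl, DMPU, THF, −78 °C
Reagents that add atoms: methylmagnesium bromide, C[Mg]Br; chlorotrimethylsilane, C[Si](C)(C)Cl
Why: Copper-catalysed conjugate addition builds the gem-dimethyl carbon and TMSCl traps the enolate regiospecifically as the enol ether on the quaternary side (conjugate addition–enolate trapping).

Step 2
Reactants: 2 trimethyl[(3,3-dimethylcyclohex-1-en-1-yl)oxy]silane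
Product: 3 rac-[(5,5-dimethylbicyclo[4.1.0]heptan-1-yl)oxy]trimethylsilane
Conditions: Et2Zn, CH2I2, CH2Cl2, 0 °C → rt
Reagents that add atoms: diiodomethane, ICI
Why: Simmons–Smith cyclopropanation (Furukawa variant) of the electron-rich silyl enol ether gives the siloxycyclopropane, and no stereocontrol is needed because both centres are lost in step 3.

Step 3
Reactants: 3 rac-[(5,5-dimethylbicyclo[4.1.0]heptan-1-yl)oxy]trimethylsilane
Product: 5 4,4-dimethylcyclohept-2-en-1-one, via 3-chloro-4,4-dimethylcycloheptan-1-one 4 (not isolated)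
Conditions: FeCl3, DMF, 0 °C → rt; then NaOAc, MeOH, reflux
Reagents that add atoms: none
Why: Ito–Saegusa ring expansion: FeCl3 oxidises the siloxycyclopropane, the ring-fusion bond cleaves to the β-chloro ketone, and NaOAc eliminates HCl (E1cB), which places the enone double bond next to the quaternary carbon.

Step 4
Reactants: 5 4,4-dimethylcyclohept-2-en-1-one
Product: 6 (1R)-4,4-dimethylcyclohept-2-en-1-ol
Conditions: (S)-Me-CBS (10 mol %), BH3·SMe2, THF, −40 °C
Reagents that add atoms: none
Why: Corey–Bakshi–Shibata reduction with the alkene arm acting as the large group should deliver hydride to one carbonyl face and set the carbinol centre as R, the only catalyst-set stereocentre of this fragment.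

Step 5
Reactants: 6 (1R)-4,4-dimethylcyclohept-2-en-1-ol
Product: 7 (1S,2R,7R)-6,6-dimethylbicyclo[5.1.0]octan-2-ol
Conditions: Et2Zn, CH2I2, CH2Cl2, −10 °C → rt
Reagents that add atoms: diiodomethane, ICI
Why: Hydroxyl-directed Simmons–Smith cyclopropanation delivers CH2 syn to the zinc alkoxide of a cycloheptenol, so the carbinol centre relays its configuration to C1 and C7 (C7 becomes ring-fusion carbon C3a of the target).

Step 6
Reactants: 7 (1S,2R,7R)-6,6-dimethylbicyclo[5.1.0]octan-2-ol
Product: 8 (1S,7R)-6,6-dimethylbicyclo[5.1.0]octan-2-one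
Conditions: Dess–Martin periodinane, NaHCO3, CH2Cl2, rt
Reagents that add atoms: none
Why: Buffered Dess–Martin oxidation removes the now superfluous carbinol centre without opening or epimerising the cis-fused cyclopropyl ketone.

Step 7
Reactants: 8 (1S,7R)-6,6-dimethylbicyclo[5.1.0]octan-2-one
Product: 9 (1S,7R)-6,6-dimethyl-2-methylidenebicyclo[5.1.0]octane
Conditions: Ph3PCH3Br, KOt-Bu, THF, 0 °C → rt
Reagents that add atoms: methyltriphenylphosphonium bromide, C[P+](c1ccccc1)(c1ccccc1)c1ccccc1.[Br-]
Why: Wittig methylenation converts the cyclopropyl ketone into the vinylcyclopropane without touching the cyclopropane stereocentres.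

Step 8
Reactants: 10 3-methylbut-2-en-1-ol
Product: 11 tert-butyl(dimethyl)[(3-methylbut-2-en-1-yl)oxy]silane
Conditions: TBSCl, imidazole, DMF, rt
Reagents that add atoms: tert-butyldimethylsilyl chloride, CC(C)(C)[Si](C)(C)Cl
Why: Standard silylation gives a protecting group that survives LDA and is removed by fluoride at the lactonisation stage.

Step 9
Reactants: 11 tert-butyl(dimethyl)[(3-methylbut-2-en-1-yl)oxy]silane
Product: 12 (2E)-4-{[tert-butyl(dimethyl)silyl]oxy}-2-methylbut-2-en-1-ol
Conditions: SeO2 (cat.), t-BuOOH, salicylic acid (cat.), CH2Cl2, rt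
Reagents that add atoms: tert-butyl hydroperoxide, CC(C)(C)OO (oxygen atom, transferred via catalytic selenium dioxide, O=[Se]=O)
Why: Riley-type allylic oxidation of a gem-dimethyl alkene is selective for the E-methyl group (ene reaction then [2,3]-shift), which gives the E-allylic alcohol needed for the chair Claisen transition state.

Step 10
Reactants: 13 (2R)-2-hydroxybutanedioic acid [(R)-malic acid]
Product: 15 (3R)-3-hydroxy-4-methoxy-4-oxobutanoic acid, via (3R)-2,5-dioxooxolan-3-yl trifluoroacetate 14 (not isolated)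
Conditions: (CF3CO)2O, 0 °C → rt; evaporate; MeOH, rt
Reagents that add atoms: methanol, CO
Why: The O-trifluoroacetyl cyclic anhydride is opened by methanol at the more electrophilic carbonyl next to the acyloxy group and then deacylated, leaving the C4 acid free (regioselective anhydride alcoholysis).

Step 11
Reactants: 12 (2E)-4-{[tert-butyl(dimethyl)silyl]oxy}-2-methylbut-2-en-1-ol; 15 (3R)-3-hydroxy-4-methoxy-4-oxobutanoic acid
Product: 16 1-methyl 4-[(2E)-4-{[tert-butyl(dimethyl)silyl]oxy}-2-methylbut-2-en-1-yl] (2R)-2-hydroxybutanedioate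
Conditions: EDC·HCl, DMAP (cat.), CH2Cl2, 0 °C
Reagents that add atoms: none
Why: Steglich-type carbodiimide esterification joins the free acid to the primary allylic alcohol, which should react much faster than the hindered secondary hydroxyl of 15.

Step 12
Reactants: 16 1-methyl 4-[(2E)-4-{[tert-butyl(dimethyl)silyl]oxy}-2-methylbut-2-en-1-yl] (2R)-2-hydroxybutanedioate
Product: 18 (2S,3R)-2-[(2R)-1-{[tert-butyl(dimethyl)silyl]oxy}-3-methylbut-3-en-2-yl]-3-hydroxy-4-methoxy-4-oxobutanoic acid, via dilithium enolate-alkoxide of the allyl ester 17 (not isolated)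
Conditions: LDA (2.3 equiv), THF, −78 °C → 50 °C; dilute HCl work-up
Reagents that add atoms: none
Why: Ester-enolate (Ireland–Claisen-type) [3,3] rearrangement of the Fráter–Seebach dianion, in which the alkoxide protects C2 and chelates the enolate as the Z(O) isomer, the allyl unit adds to the enolate face anti to the carbinol substituent (sets C2 of 18), and the chair transition state with the E-alkene sets the isopropenyl-bearing centre.

Step 13
Reactants: 18 (2S,3R)-2-[(2R)-1-{[tert-butyl(dimethyl)silyl]oxy}-3-methylbut-3-en-2-yl]-3-hydroxy-4-methoxy-4-oxobutanoic acid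
Product: 20 methyl (2R,3R)-3-[(2R)-1-{[tert-butyl(dimethyl)silyl]oxy}-3-methylbut-3-en-2-yl]-2,4-dihydroxybutanoate, via isobutyl carbonic mixed anhydride 19 (not isolated)
Conditions: i-BuOCOCl, N-methylmorpholine, THF, −15 °C; then NaBH4, THF/H2O, −15 → 0 °C; used directly
Reagents that add atoms: none
Why: Mixed-anhydride activation followed by borohydride reduces only the carboxylic acid and avoids borane, which would hydroborate the isopropenyl group.

Step 14
Reactants: 20 methyl (2R,3R)-3-[(2R)-1-{[tert-butyl(dimethyl)silyl]oxy}-3-methylbut-3-en-2-yl]-2,4-dihydroxybutanoate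
Product: 21 methyl (2S,3R)-2,4-bis(acetyloxy)-3-[(2R)-1-{[tert-butyl(dimethyl)silyl]oxy}-3-methylbut-3-en-2-yl]butanoate
Conditions: PPh3, DIAD, AcOH (excess), THF, 0 °C → rt
Reagents that add atoms: acetic acid, CC(=O)O
Why: Double Mitsunobu reaction acetylates the primary alcohol and displaces the activated α-hydroxy ester by SN2 with inversion, converting the 2R carbinol into the 2S acetate required in the lactone.

Step 15
Reactants: 21 methyl (2S,3R)-2,4-bis(acetyloxy)-3-[(2R)-1-{[tert-butyl(dimethyl)silyl]oxy}-3-methylbut-3-en-2-yl]butanoate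
Product: 23 [(3S,4R,5R)-3-(acetyloxy)-2-oxo-5-(prop-1-en-2-yl)oxan-4-yl]methyl acetate, via desilylated hydroxy ester 22 (not isolated)
Conditions: HF·pyridine, THF, 0 °C → rt; then TsOH (cat.), PhH, 60 °C
Reagents that add atoms: none
Why: Fluoride removes the silyl ether and acid catalysis closes the six-membered lactone by intramolecular transesterification onto the α-acetoxy methyl ester, the only acyl group that allows a 6-ring closure once both other hydroxyls are acetylated.

Step 16
Reactants: 23 [(3S,4R,5R)-3-(acetyloxy)-2-oxo-5-(prop-1-en-2-yl)oxan-4-yl]methyl acetate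
Product: 25 [(3S,4R,5R)-3-(acetyloxy)-2-oxo-5-(3-oxoprop-1-en-2-yl)oxan-4-yl]methyl acetate, via allylic alcohol 24 (not isolated)
Conditions: SeO2 (cat.), t-BuOOH, CH2Cl2, rt; filter; then MnO2, CH2Cl2, rt
Reagents that add atoms: tert-butyl hydroperoxide, CC(C)(C)OO (oxygen atom, transferred via catalytic selenium dioxide, O=[Se]=O)
Why: Riley oxidation of the 1,1-disubstituted alkene should attack the methyl group in preference to the hindered tertiary allylic C–H, and MnO2 completes the oxidation to the 2-substituted acrolein, which turns the unactivated isopropenyl group into a radical acceptor.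

Step 17
Reactants: 9 (1S,7R)-6,6-dimethyl-2-methylidenebicyclo[5.1.0]octane; 25 [(3S,4R,5R)-3-(acetyloxy)-2-oxo-5-(3-oxoprop-1-en-2-yl)oxan-4-yl]methyl acetate
Product: 26 [(3S,4R,5R)-3-(acetyloxy)-5-[(1S,3aR,8aS)-1-formyl-4,4-dimethyl-8-methylidenedecahydroazulen-1-yl]-2-oxooxan-4-yl]methyl acetate
Conditions: PhSSPh (0.3 equiv), AIBN (cat.), hν (sunlamp), PhH, 60 °C; 9 (1.5–2 equiv) added slowly to concentrated 25
Reagents that add atoms: none
Why: PhS• adds to the exocyclic CH2 of 9, the tertiary cyclopropylcarbinyl radical opens by cleavage of the external cyclopropane bond (C1–C8 of 9, the bond best aligned with the radical p-orbital) to a primary homoallyl radical, this adds to the CH2 terminus of enal 25, and the α-formyl tertiary radical closes onto the new ring alkene, after which β-scission expels PhS•, restores the exocyclic methylidene and carries the chain. The closest known reaction type is the thiyl-radical-catalysed [3+2] annulation of vinylcyclopropanes with electron-poor alkenes. The cyclopentane closes by 5-exo-trig attack of the C1 radical on C8a (target locants), preferred over 6-endo attack at C8. C8a is set cis to C3a because the three-atom tether from C3a can only reach the same face of the cycloheptene, and C1 is set by the large lactonyl group taking the exo (convex) position while the small formyl group points towards the seven-membered ring; A1,3 strain at the radical (lactone C5–H eclipsing the formyl-bearing bond, attack anti to lactone C4) favours the same face, so the two enantiopure partners should be matched. The step needs chemoselective addition of the nucleophilic primary radical to the enal and not to a second molecule of 9 (secured by polarity matching and by keeping 25 concentrated while 9 is added slowly) and regioselective opening of the external cyclopropane bond (secured by stereoelectronics and fast trapping).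

Step 18
Reactants: 26 [(3S,4R,5R)-3-(acetyloxy)-5-[(1S,3aR,8aS)-1-formyl-4,4-dimethyl-8-methylidenedecahydroazulen-1-yl]-2-oxooxan-4-yl]methyl acetate
Product: 28 [(3S,4R,5R)-3-(acetyloxy)-2-oxo-5-[(1R,3aR,8aS)-1,4,4-trimethyl-8-methylidenedecahydroazulen-1-yl]oxan-4-yl]methyl acetate, via tosylhydrazone 27 (not isolated)
Conditions: TsNHNH2, THF, rt; then catecholborane, CHCl3, 0 °C; NaOAc·3H2O, 60 °C
Reagents that add atoms: none
Why: Caglioti-type reduction: the tosylhydrazone of the non-enolisable neopentyl aldehyde is hydroborated by catecholborane and acetate triggers loss of sulfinate and N2 to give the methyl group, under conditions that should leave the lactone, the acetates and the exocyclic alkene untouched.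

## Compound list

1 | 3-methylcyclohex-2-en-1-one | CC1=CC(=O)CCC1 | starting material
2 | trimethyl[(3,3-dimethylcyclohex-1-en-1-yl)oxy]silane | C[Si](C)(C)OC1=CC(C)(C)CCC1 | intermediate
3 | rac-[(5,5-dimethylbicyclo[4.1.0]heptan-1-yl)oxy]trimethylsilane | C[Si](C)(C)OC12CCCC(C)(C)C1C2 | intermediate
4 | rac-3-chloro-4,4-dimethylcycloheptan-1-one | O=C1CC(Cl)C(C)(C)CCC1 | intermediate
5 | 4,4-dimethylcyclohept-2-en-1-one | O=C1C=CC(C)(C)CCC1 | intermediate
6 | (1R)-4,4-dimethylcyclohept-2-en-1-ol | O[C@@H]1CCCC(C)(C)C=C1 | intermediate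
7 | (1S,2R,7R)-6,6-dimethylbicyclo[5.1.0]octan-2-ol | O[C@@H]1CCCC(C)(C)[C@@H]2C[C@H]12 | intermediate
8 | (1S,7R)-6,6-dimethylbicyclo[5.1.0]octan-2-one | O=C1CCCC(C)(C)[C@@H]2C[C@H]12 | intermediate
9 | (1S,7R)-6,6-dimethyl-2-methylidenebicyclo[5.1.0]octane | C=C1CCCC(C)(C)[C@@H]2C[C@H]12 | intermediate
10 | 3-methylbut-2-en-1-ol | CC(C)=CCO | starting material
11 | tert-butyl(dimethyl)[(3-methylbut-2-en-1-yl)oxy]silane | CC(C)=CCO[Si](C)(C)C(C)(C)C | intermediate
12 | (2E)-4-{[tert-butyl(dimethyl)silyl]oxy}-2-methylbut-2-en-1-ol | OC/C(C)=C/CO[Si](C)(C)C(C)(C)C | intermediate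
13 | (2R)-2-hydroxybutanedioic acid [(R)-malic acid] | O[C@H](CC(O)=O)C(O)=O | starting material
14 | (3R)-2,5-dioxooxolan-3-yl trifluoroacetate | O=C(O[C@@H]1CC(=O)OC1=O)C(F)(F)F | intermediate
15 | (3R)-3-hydroxy-4-methoxy-4-oxobutanoic acid | COC(=O)[C@H](O)CC(O)=O | intermediate
16 | 1-methyl 4-[(2E)-4-{[tert-butyl(dimethyl)silyl]oxy}-2-methylbut-2-en-1-yl] (2R)-2-hydroxybutanedioate | COC(=O)[C@H](O)CC(=O)OC/C(C)=C/CO[Si](C)(C)C(C)(C)C | intermediate
17 | dilithium (Z)-enolate-alkoxide of 16 | [Li+].[Li+].COC(=O)[C@H]([O-])/C=C(\[O-])OC/C(C)=C/CO[Si](C)(C)C(C)(C)C | intermediate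
18 | (2S,3R)-2-[(2R)-1-{[tert-butyl(dimethyl)silyl]oxy}-3-methylbut-3-en-2-yl]-3-hydroxy-4-methoxy-4-oxobutanoic acid | CC(=C)[C@H](CO[Si](C)(C)C(C)(C)C)[C@H](C(O)=O)[C@@H](O)C(=O)OC | intermediate
19 | isobutyl carbonic mixed anhydride of 18 | CC(=C)[C@H](CO[Si](C)(C)C(C)(C)C)[C@H](C(=O)OC(=O)OCC(C)C)[C@@H](O)C(=O)OC | intermediate
20 | methyl (2R,3R)-3-[(2R)-1-{[tert-butyl(dimethyl)silyl]oxy}-3-methylbut-3-en-2-yl]-2,4-dihydroxybutanoate | CC(=C)[C@H](CO[Si](C)(C)C(C)(C)C)[C@H](CO)[C@@H](O)C(=O)OC | intermediate
21 | methyl (2S,3R)-2,4-bis(acetyloxy)-3-[(2R)-1-{[tert-butyl(dimethyl)silyl]oxy}-3-methylbut-3-en-2-yl]butanoate | CC(=C)[C@H](CO[Si](C)(C)C(C)(C)C)[C@H](COC(C)=O)[C@H](OC(C)=O)C(=O)OC | intermediate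
22 | methyl (2S,3R)-2,4-bis(acetyloxy)-3-[(2R)-1-hydroxy-3-methylbut-3-en-2-yl]butanoate | CC(=C)[C@H](CO)[C@H](COC(C)=O)[C@H](OC(C)=O)C(=O)OC | intermediate
23 | [(3S,4R,5R)-3-(acetyloxy)-2-oxo-5-(prop-1-en-2-yl)oxan-4-yl]methyl acetate | CC(=C)[C@@H]1COC(=O)[C@@H](OC(C)=O)[C@H]1COC(C)=O | intermediate
24 | [(3S,4R,5R)-3-(acetyloxy)-5-(3-hydroxyprop-1-en-2-yl)-2-oxooxan-4-yl]methyl acetate | OCC(=C)[C@@H]1COC(=O)[C@@H](OC(C)=O)[C@H]1COC(C)=O | intermediate
25 | [(3S,4R,5R)-3-(acetyloxy)-2-oxo-5-(3-oxoprop-1-en-2-yl)oxan-4-yl]methyl acetate | O=CC(=C)[C@@H]1COC(=O)[C@@H](OC(C)=O)[C@H]1COC(C)=O | intermediate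
26 | [(3S,4R,5R)-3-(acetyloxy)-5-[(1S,3aR,8aS)-1-formyl-4,4-dimethyl-8-methylidenedecahydroazulen-1-yl]-2-oxooxan-4-yl]methyl acetate | C=C1CCCC(C)(C)[C@@H]2CC[C@@](C=O)([C@@H]3COC(=O)[C@@H](OC(C)=O)[C@H]3COC(C)=O)[C@H]12 | intermediate
27 | (E)-tosylhydrazone of 26 | C=C1CCCC(C)(C)[C@@H]2CC[C@@](/C=N/NS(=O)(=O)c3ccc(C)cc3)([C@@H]4COC(=O)[C@@H](OC(C)=O)[C@H]4COC(C)=O)[C@H]12 | intermediate
28 | [(3S,4R,5R)-3-(acetyloxy)-2-oxo-5-[(1R,3aR,8aS)-1,4,4-trimethyl-8-methylidenedecahydroazulen-1-yl]oxan-4-yl]methyl acetate | C=C1CCCC(C)(C)[C@@H]2CC[C@@](C)([C@@H]3COC(=O)[C@@H](OC(C)=O)[C@H]3COC(C)=O)[C@H]12 | target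

## Step count and risks

Total step count: 18 (steps 1–7 vinylcyclopropane, steps 8–16 lactone enal, steps 17–18 union and adjustment).
Longest linear sequence: 10 steps (10 → 11 → 12 → 16 → 18 → 20 → 21 → 23 → 25 → 26 → 28; steps 8, 9, 11–18).

Steps most likely to fail:

Step 17. The cyclopropylcarbinyl radical may open at the internal cyclopropane bond (ring expansion to a cyclooctenyl radical), the vinylcyclopropane may oligomerise before the primary radical is trapped, or the facial selectivity at C1 may be low. The fallback makes the same primary radical without a radical ring opening. It sets out from 8: addition of PhSCH2Li (thioanisole, n-BuLi, DABCO, THF, 0 °C) should give the tertiary carbinol (1S,7R)-6,6-dimethyl-2-[(phenylsulfanyl)methyl]bicyclo[5.1.0]octan-2-ol F1. A Julia cyclopropylcarbinyl–homoallyl rearrangement (MgBr2·OEt2 or 48% HBr, Et2O, 0 °C) then opens the cyclopropane ionically at its CH2 carbon to the homoallylic bromide ({[(3R)-3-(bromomethyl)-4,4-dimethylcyclohept-1-en-1-yl]methyl}sulfanyl)benzene F2. F2 and 25 with (Bu3Sn)2, hν, PhH, 80 °C (bromine abstraction, Giese addition, 5-exo cyclisation, β-scission of the thiyl radical) should give 26, where the route is rejoined.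

Step 14. SN2 displacement at the β-branched α-hydroxy ester may be slow, elimination may compete, or the 1,3-diol ester may close to the five-membered lactone before it is acetylated. The fallback separates capping from inversion and sets out from 20: selective acetylation of the primary hydroxyl (AcCl, 2,4,6-collidine, CH2Cl2, −78 °C) should give methyl (2R,3R)-4-(acetyloxy)-3-[(2R)-1-{[tert-butyl(dimethyl)silyl]oxy}-3-methylbut-3-en-2-yl]-2-hydroxybutanoate F3. Tf2O and 2,6-lutidine (CH2Cl2, −78 °C) convert it into the triflate methyl (2R,3R)-4-(acetyloxy)-3-[(2R)-1-{[tert-butyl(dimethyl)silyl]oxy}-3-methylbut-3-en-2-yl]-2-{[(trifluoromethyl)sulfonyl]oxy}butanoate F4, and CsOAc with 18-crown-6 in toluene displaces it with inversion to give 21.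

Step 16. The SeO2 ene reaction may attack the tertiary allylic C5–H, stall at low conversion, or over-oxidise. The fallback reaches the allylic alcohol through an epoxide and sets out from 23: epoxidation of its only alkene (mCPBA, NaHCO3, CH2Cl2, 0 °C) should give [(3S,4R,5S)-3-(acetyloxy)-5-(2-methyloxiran-2-yl)-2-oxooxan-4-yl]methyl acetate F5 as a mixture of epoxide epimers. Titanocene(III) chloride (Cp2TiCl2, Mn, THF, rt) opens the epoxide to the tertiary radical, which loses a methyl hydrogen to give allylic alcohol 24; this is isolated and oxidised with MnO2 to 25 as in step 16.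

Further compounds
F1 | step 17 | (1S,7R)-6,6-dimethyl-2-[(phenylsulfanyl)methyl]bicyclo[5.1.0]octan-2-ol (C2 epimers) | OC1(CSc2ccccc2)CCCC(C)(C)[C@@H]2C[C@H]12
F2 | step 17 | ({[(3R)-3-(bromomethyl)-4,4-dimethylcyclohept-1-en-1-yl]methyl}sulfanyl)benzene | CC1(C)CCCC(CSc2ccccc2)=C[C@H]1CBr
F3 | step 14 | methyl (2R,3R)-4-(acetyloxy)-3-[(2R)-1-{[tert-butyl(dimethyl)silyl]oxy}-3-methylbut-3-en-2-yl]-2-hydroxybutanoate | CC(=C)[C@H](CO[Si](C)(C)C(C)(C)C)[C@H](COC(C)=O)[C@@H](O)C(=O)OC
F4 | step 14 | methyl (2R,3R)-4-(acetyloxy)-3-[(2R)-1-{[tert-butyl(dimethyl)silyl]oxy}-3-methylbut-3-en-2-yl]-2-{[(trifluoromethyl)sulfonyl]oxy}butanoate | CC(=C)[C@H](CO[Si](C)(C)C(C)(C)C)[C@H](COC(C)=O)[C@@H](OS(=O)(=O)C(F)(F)F)C(=O)OC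
F5 | step 16 | [(3S,4R,5S)-3-(acetyloxy)-5-(2-methyloxiran-2-yl)-2-oxooxan-4-yl]methyl acetate (epoxide epimers) | CC1(CO1)[C@@H]2COC(=O)[C@@H](OC(C)=O)[C@H]2COC(C)=O
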